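The inner dihydrofuran is cut at its C2–C3 bond. C3, which is shared with the seven-membered ring and bonded to the central arene (ring A) and the resorcinol ring (ring B), is traced back to the carbonyl carbon of a dibenzosuberone; the ortho oxygen on ring A carries a 4-methoxybenzyl group whose CH2 becomes C2. A chiral dirhodium carbene made from the derived diazo compound inserts into that C–H bond, closing the furan and fixing C3 in one operation. The precursor also carries a bromine next to the CH2 bridge and a second 4-methoxybenzyl ether, so that the outer dihydrofuran is made by the same chemistry; acid then turns both C2 centres trans.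

Key step: step 13

Remark on names: compounds 14–19 use dibenzosuberane locants (C5 carbonyl or diazo carbon, C10 the ArCH carbon, C11 the CH2; ring A = C1–C4, C4a, C11a; ring B = C5a–C9a). From 20 on, the inner dihydrofuran is O1, C2, C3 (C3 is the former C5) and the outer one O1′, C2′, C3′; ring A atoms are then lettered Ca (bears O1, former C4), Cb (H), Cc (second oxygen, former C2), Cd (former C1), Ce (bears C11) and Cf (bears C3); C10 and C11 keep their numbers.

Assumption: the absolute sense of induction of the copper hydride catalyst (step 4) is taken as written; if the first experiments show the opposite sense, the mirror-image ligand is used. In each of steps 13 and 15, the first experiments settle the choice of Rh2(PTAD)4 antipode.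

Step 1
Reactants: 1 2-bromo-3,5-dimethoxybenzoic acid
Product: 2 tert-butyl 2-bromo-3,5-dimethoxybenzoate
Conditions: Cl3CC(=NH)OtBu (2 equiv), BF3·OEt2 (cat.), CH2Cl2/cyclohexane, rt
Reagents that add atoms: tert-butyl 2,2,2-trichloroacetimidate, CC(C)(C)OC(=N)C(Cl)(Cl)Cl
Why: Acid-catalysed esterification with the trichloroacetimidate should give a tert-butyl ester that survives the basic and organometallic steps ahead and is later removed under the conditions of the ring closure.

Step 2
Reactants: 3 2′,4′-dimethoxyacetophenone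
Product: 4 N′-[1-(2,4-dimethoxyphenyl)ethylidene]-4-methylbenzenesulfonohydrazide
Conditions: TsNHNH2 (1.05 equiv), MeOH, 60 °C
Reagents that add atoms: p-toluenesulfonyl hydrazide, Cc1ccc(S(=O)(=O)NN)cc1
Why: Condensation of the methyl ketone with the sulfonyl hydrazide should give the N-tosylhydrazone that serves as carbene source in the next step.

Step 3
Reactants: 2 tert-butyl 2-bromo-3,5-dimethoxybenzoate; 4 N′-[1-(2,4-dimethoxyphenyl)ethylidene]-4-methylbenzenesulfonohydrazide
Product: 6 tert-butyl 2-[1-(2,4-dimethoxyphenyl)ethenyl]-3,5-dimethoxybenzoate, via diazoalkane 5 (not isolated)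
Conditions: Pd2(dba)3 (2.5 mol%), XPhos (10 mol%), LiOtBu (2.4 equiv), 1,4-dioxane, 100 °C
Reagents that add atoms: none
Why: Barluenga coupling: base releases diazoalkane 5 from the tosylhydrazone, the arylpalladium bromide from 2 forms a palladium carbene, and migratory insertion followed by β-hydride elimination should give the 1,1-diarylethene, a coupling known to accept ortho,ortho′-substituted partners with XPhos.

Step 4
Reactants: 6 tert-butyl 2-[1-(2,4-dimethoxyphenyl)ethenyl]-3,5-dimethoxybenzoate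
Product: 7 tert-butyl 2-[(1S)-1-(2,4-dimethoxyphenyl)-2-(4,4,5,5-tetramethyl-1,3,2-dioxaborolan-2-yl)ethyl]-3,5-dimethoxybenzoate
Conditions: CuCl (5 mol%), (R)-DTBM-SEGPHOS (5.5 mol%), KOtBu (10 mol%), HBpin (1.5 equiv), toluene, rt
Reagents that add atoms: pinacolborane, CC1(C)OBOC1(C)C
Why: Copper hydride catalysed anti-Markovnikov asymmetric hydroboration of a 1,1-disubstituted vinylarene: hydride goes to the diaryl carbon on the face chosen by the chiral bisphosphine, which must tell the twisted 2,6-disubstituted benzoate ring from the flatter dimethoxyphenyl ring, and this should set the benzylic centre (later C10) as S.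

Step 5
Reactants: 8 1,3-bis(benzyloxy)-5-bromobenzene
Product: 9 1,3-bis(benzyloxy)-5-iodobenzene
Conditions: CuI (5 mol%), N,N′-dimethylethylenediamine (10 mol%), NaI (2 equiv), 1,4-dioxane, 110 °C
Reagents that add atoms: sodium iodide, [Na+].[I-]
Why: Copper-catalysed aromatic Finkelstein exchange should give the aryl iodide, so that a bromine introduced next can be carried as a spectator through the cross-coupling.

Step 6
Reactants: 9 1,3-bis(benzyloxy)-5-iodobenzene
Product: 10 1,5-bis(benzyloxy)-2-bromo-3-iodobenzene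
Conditions: NBS (1.05 equiv), MeCN, 0 °C to rt
Reagents that add atoms: N-bromosuccinimide, O=C1CCC(=O)N1Br
Why: Electrophilic aromatic bromination should go para to one benzyloxy group and ortho to the other, next to iodine, because the position between the two ethers is the more hindered one.

Step 7
Reactants: 7 tert-butyl 2-[(1S)-1-(2,4-dimethoxyphenyl)-2-(4,4,5,5-tetramethyl-1,3,2-dioxaborolan-2-yl)ethyl]-3,5-dimethoxybenzoate; 10 1,5-bis(benzyloxy)-2-bromo-3-iodobenzene
Product: 11 tert-butyl 2-[(1S)-2-[3,5-bis(benzyloxy)-2-bromophenyl]-1-(2,4-dimethoxyphenyl)ethyl]-3,5-dimethoxybenzoate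
Conditions: Pd(OAc)2 (5 mol%), RuPhos (10 mol%), KOH (3 equiv), THF/H2O (10:1), 70 °C
Reagents that add atoms: none
Why: B-alkyl Suzuki–Miyaura coupling in which oxidative addition should take the C–I bond and spare the hindered, electron-rich C–Br bond, while the stereocenter β to boron is not involved.

Step 8
Reactants: 11 tert-butyl 2-[(1S)-2-[3,5-bis(benzyloxy)-2-bromophenyl]-1-(2,4-dimethoxyphenyl)ethyl]-3,5-dimethoxybenzoate
Product: 14 (10S)-2,4-bis(benzyloxy)-1-bromo-10-(2,4-dimethoxyphenyl)-7,9-dimethoxy-10,11-dihydro-5H-dibenzo[a,d][7]annulen-5-one, via carboxylic acid 12 (not isolated), via mixed trifluoroacetic anhydride 13 (not isolated)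
Conditions: TFA/CH2Cl2 (1:3), 0 °C to rt; concentrate; TFAA (3 equiv), CH2Cl2, 0 °C to rt
Reagents that add atoms: none
Why: Acidolysis of the tert-butyl ester and intramolecular Friedel–Crafts acylation through the mixed anhydride should close the seven-membered ketone at the only open position ortho to the CH2 group, which is ortho and para to the two benzyloxy groups, whereas the ring position of the dimethoxyphenyl group that could reach the acyl carbon is meta to both methoxy groups.

Step 9
Reactants: 14 (10S)-2,4-bis(benzyloxy)-1-bromo-10-(2,4-dimethoxyphenyl)-7,9-dimethoxy-10,11-dihydro-5H-dibenzo[a,d][7]annulen-5-one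
Product: 15 (10S)-1-bromo-10-(2,4-dimethoxyphenyl)-2,4-dihydroxy-7,9-dimethoxy-10,11-dihydro-5H-dibenzo[a,d][7]annulen-5-one
Conditions: BCl3 (6 equiv), C6HMe5 (8 equiv), CH2Cl2, −78 °C; MeOH, aqueous work-up
Reagents that add atoms: none
Why: Lewis acid debenzylation with BCl3 and pentamethylbenzene as cation trap should cleave both aryl benzyl ethers at low temperature and leave the methyl ethers, none of which is ortho to the ketone, and the aryl bromide.

Step 10
Reactants: 15 (10S)-1-bromo-10-(2,4-dimethoxyphenyl)-2,4-dihydroxy-7,9-dimethoxy-10,11-dihydro-5H-dibenzo[a,d][7]annulen-5-one; 16 4-methoxybenzyl chloride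
Product: 17 (10S)-1-bromo-10-(2,4-dimethoxyphenyl)-7,9-dimethoxy-2,4-bis[(4-methoxybenzyl)oxy]-10,11-dihydro-5H-dibenzo[a,d][7]annulen-5-one
Conditions: 16 (2.6 equiv), K2CO3 (4 equiv), n-Bu4NI (cat.), DMF, 60 °C
Reagents that add atoms: none
Why: Williamson etherification should alkylate both phenols, the hydrogen-bonded one at C4 needing warm DMF.

Step 11
Reactants: 17 (10S)-1-bromo-10-(2,4-dimethoxyphenyl)-7,9-dimethoxy-2,4-bis[(4-methoxybenzyl)oxy]-10,11-dihydro-5H-dibenzo[a,d][7]annulen-5-one
Product: 18 hydrazone of 17 (5-hydrazinylidene, C=N geometry not assigned)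
Conditions: N2H4·H2O (30 equiv), AcOH (cat.), n-BuOH, 110 °C
Reagents that add atoms: hydrazine (as the monohydrate), NN
Why: Acid-catalysed hydrazone condensation with a large excess of hydrazine should convert the hindered diaryl ketone without touching the ethers or the bromide.

Step 12
Reactants: 18 hydrazone of 17
Product: 19 (10S)-1-bromo-5-diazo-10-(2,4-dimethoxyphenyl)-7,9-dimethoxy-2,4-bis[(4-methoxybenzyl)oxy]-10,11-dihydro-5H-dibenzo[a,d][7]annulene
Conditions: MnO2 (10 equiv), CH2Cl2, 0 °C; filtration through Celite; the cold solution is used at once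
Reagents that add atoms: none
Why: Dehydrogenation of the hydrazone with MnO2 should give the diaryl (donor/donor) diazo compound, which is stable enough to be filtered and handled cold.

Step 13
Reactants: 19 (10S)-1-bromo-5-diazo-10-(2,4-dimethoxyphenyl)-7,9-dimethoxy-2,4-bis[(4-methoxybenzyl)oxy]-10,11-dihydro-5H-dibenzo[a,d][7]annulene
Product: 20 (2R,3S,10S)-tetracycle with a cis inner dihydrofuran: C2 bears 4-methoxyphenyl, Cd bears Br, Cc bears the remaining 4-methoxybenzyl ether, C10 bears 2,4-dimethoxyphenyl, ring B is 7,9-dimethoxy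
Conditions: Rh2(PTAD)4 (1 mol%; ligand antipode chosen to give 20), CH2Cl2, −20 °C to rt, slow addition of 19
Reagents that add atoms: none
Why: Loss of N2 from 19 at rhodium gives a diaryl rhodium carbene at C5, which takes hydrogen in a hydride-like transfer from the ether CH2 on the C4 oxygen and forms the C2–C3 bond, a formal 1,5 C–H insertion. The closest known reaction type is the enantioselective intramolecular C–H insertion of donor/donor rhodium carbenes from 2-(benzyloxy)benzophenone hydrazones, which gives cis-2,3-diaryl-2,3-dihydrobenzofurans. The one ring formed is the five-membered dihydrofuran, closed by C–C bond formation between the carbene carbon and the fifth atom of the C4–O–CH2 tether, fused to ring A and to the seven-membered ring. C3 is set by the face of the carbene that receives hydrogen, which the chiral carboxylate ligands decide together with the C10 centre (the catalyst antipode is chosen for the matched pair), and C2 arises cis to the ring B aryl as the kinetic outcome of this insertion, to be corrected in step 16. The step needs site selectivity and suppression of azine or dimer formation: only the C4 ether CH2 lies 1,5 to the carbene, the second 4-methoxybenzyl ether is para to it and out of reach, the reacting C–H bond is activated by oxygen and by the 4-methoxyphenyl ring, and slow addition keeps the diazo concentration low.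

Step 14
Reactants: 20 (2R,3S,10S)-bromo tetracycle; 21 3,5-dimethoxybenzonitrile
Product: 24 (2R,3S,10S)-Cd-[(3,5-dimethoxyphenyl)(hydrazinylidene)methyl] analogue of 20, via aryllithium 22 (not isolated), via lithium ketimide 23 (not isolated)
Conditions: t-BuLi (2.1 equiv), THF, −78 °C; 21 (1.5 equiv), −78 to 0 °C; then N2H4·H2O (20 equiv), AcOH (5 equiv), EtOH, 70 °C
Reagents that add atoms: hydrazine (as the monohydrate), NN
Why: Bromine–lithium exchange, addition of the aryllithium to the nitrile and transimination of the ketimide with hydrazine should deliver the hindered diaryl hydrazone without a condensation on a di-ortho-substituted ketone, the low temperature avoiding deprotonation of the dihydrofuran and of the ortho benzylic ether.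

Step 15
Reactants: 24 (2R,3S,10S)-hydrazone
Product: 26 (2R,3S,10S,2′S,3′R)-octamethyl ether of the target skeleton with both dihydrofurans cis, via diazo compound 25 (not isolated)
Conditions: MnO2 (10 equiv), CH2Cl2, 0 °C; filtration; Rh2(PTAD)4 (2 mol%; ligand antipode chosen to give 26), CH2Cl2, 0 °C to rt
Reagents that add atoms: none
Why: A second donor/donor rhodium carbene C–H insertion, now into the CH2 of the 4-methoxybenzyl ether on Cc, should close the outer dihydrofuran; C3′ is set as R by the catalyst (the antipode of that used in step 13 is proposed because C3′ has the opposite sense within its own benzofuran frame) and C2′ forms cis.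

Step 16
Reactants: 26 (2R,3S,10S,2′S,3′R)-octamethyl ether
Product: 27 (2S,3S,10S,2′R,3′R)-octamethyl ether of the target (both dihydrofurans trans)
Conditions: TFA (10 equiv), CH2Cl2, 0 °C to rt
Reagents that add atoms: none
Why: Acid-mediated epimerisation: reversible ionisation of each C2–O bond to the 4-methoxybenzylic cation and reclosure by the phenol should turn C2 and C2′ to the more stable trans arrangement while C3, C3′ and C10 are not touched.

Step 17
Reactants: 27 (2S,3S,10S,2′R,3′R)-octamethyl ether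
Product: 28 CNP0154047.3 (target, octaphenol)
Conditions: BBr3 (24 equiv), CH2Cl2, −78 °C to rt; MeOH, aqueous NaHCO3
Reagents that add atoms: none
Why: Lewis acid ether cleavage with BBr3 should remove all eight methyl groups, and the trans dihydrofurans are the thermodynamic forms under these conditions, so no stereocenter should change.

Compound list
1 | 2-bromo-3,5-dimethoxybenzoic acid | OC(=O)c1cc(OC)cc(OC)c1Br | starting material
2 | tert-butyl 2-bromo-3,5-dimethoxybenzoate | CC(C)(C)OC(=O)c1cc(OC)cc(OC)c1Br | intermediate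
3 | 2′,4′-dimethoxyacetophenone | CC(=O)c1ccc(OC)cc1OC | starting material
4 | N′-[1-(2,4-dimethoxyphenyl)ethylidene]-4-methylbenzenesulfonohydrazide | CC(=NNS(=O)(=O)c1ccc(C)cc1)c1ccc(OC)cc1OC | intermediate
5 | 1-(1-diazoethyl)-2,4-dimethoxybenzene | CC(=[N+]=[N-])c1ccc(OC)cc1OC | intermediate (not isolated)
6 | tert-butyl 2-[1-(2,4-dimethoxyphenyl)ethenyl]-3,5-dimethoxybenzoate | CC(C)(C)OC(=O)c1cc(OC)cc(OC)c1C(=C)c1ccc(OC)cc1OC | intermediate
7 | tert-butyl 2-[(1S)-1-(2,4-dimethoxyphenyl)-2-(4,4,5,5-tetramethyl-1,3,2-dioxaborolan-2-yl)ethyl]-3,5-dimethoxybenzoate | CC(C)(C)OC(=O)c1cc(OC)cc(OC)c1[C@H](c1ccc(OC)cc1OC)CB1OC(C)(C)C(C)(C)O1 | intermediate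
8 | 1,3-bis(benzyloxy)-5-bromobenzene | Brc1cc(OCc2ccccc2)cc(OCc2ccccc2)c1 | starting material
9 | 1,3-bis(benzyloxy)-5-iodobenzene | Ic1cc(OCc2ccccc2)cc(OCc2ccccc2)c1 | intermediate
10 | 1,5-bis(benzyloxy)-2-bromo-3-iodobenzene | Ic1cc(OCc2ccccc2)cc(OCc2ccccc2)c1Br | intermediate
11 | tert-butyl 2-[(1S)-2-[3,5-bis(benzyloxy)-2-bromophenyl]-1-(2,4-dimethoxyphenyl)ethyl]-3,5-dimethoxybenzoate | CC(C)(C)OC(=O)c1cc(OC)cc(OC)c1[C@H](c1ccc(OC)cc1OC)Cc1cc(OCc2ccccc2)cc(OCc2ccccc2)c1Br | intermediate
12 | 2-[(1S)-2-[3,5-bis(benzyloxy)-2-bromophenyl]-1-(2,4-dimethoxyphenyl)ethyl]-3,5-dimethoxybenzoic acid | OC(=O)c1cc(OC)cc(OC)c1[C@H](c1ccc(OC)cc1OC)Cc1cc(OCc2ccccc2)cc(OCc2ccccc2)c1Br | intermediate (not isolated)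
13 | mixed anhydride of acid 12 with trifluoroacetic acid | O=C(OC(=O)C(F)(F)F)c1cc(OC)cc(OC)c1[C@H](c1ccc(OC)cc1OC)Cc1cc(OCc2ccccc2)cc(OCc2ccccc2)c1Br | intermediate (not isolated)
14 | (10S)-2,4-bis(benzyloxy)-1-bromo-10-(2,4-dimethoxyphenyl)-7,9-dimethoxy-10,11-dihydro-5H-dibenzo[a,d][7]annulen-5-one | O=C1c2cc(OC)cc(OC)c2[C@H](c2ccc(OC)cc2OC)Cc2c(Br)c(OCc3ccccc3)cc(OCc3ccccc3)c21 | intermediate
15 | (10S)-1-bromo-10-(2,4-dimethoxyphenyl)-2,4-dihydroxy-7,9-dimethoxy-10,11-dihydro-5H-dibenzo[a,d][7]annulen-5-one | O=C1c2cc(OC)cc(OC)c2[C@H](c2ccc(OC)cc2OC)Cc2c(Br)c(O)cc(O)c21 | intermediate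
16 | 4-methoxybenzyl chloride | COc1ccc(CCl)cc1 | starting material
17 | (10S)-1-bromo-10-(2,4-dimethoxyphenyl)-7,9-dimethoxy-2,4-bis[(4-methoxybenzyl)oxy]-10,11-dihydro-5H-dibenzo[a,d][7]annulen-5-one | O=C1c2cc(OC)cc(OC)c2[C@H](c2ccc(OC)cc2OC)Cc2c(Br)c(OCc3ccc(OC)cc3)cc(OCc3ccc(OC)cc3)c21 | intermediate
18 | hydrazone of 17 (5-hydrazinylidene, C=N geometry not assigned) | NN=C1c2cc(OC)cc(OC)c2[C@H](c2ccc(OC)cc2OC)Cc2c(Br)c(OCc3ccc(OC)cc3)cc(OCc3ccc(OC)cc3)c21 | intermediate
19 | (10S)-1-bromo-5-diazo-10-(2,4-dimethoxyphenyl)-7,9-dimethoxy-2,4-bis[(4-methoxybenzyl)oxy]-10,11-dihydro-5H-dibenzo[a,d][7]annulene | [N-]=[N+]=C1c2cc(OC)cc(OC)c2[C@H](c2ccc(OC)cc2OC)Cc2c(Br)c(OCc3ccc(OC)cc3)cc(OCc3ccc(OC)cc3)c21 | intermediate (key-step precursor)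
20 | (2R,3S,10S)-bromo tetracycle, cis inner dihydrofuran (C2 4-methoxyphenyl; Cd Br; Cc O-4-methoxybenzyl; C10 2,4-dimethoxyphenyl; ring B 7,9-dimethoxy) | COc1ccc([C@@H]2Oc3cc(OCc5ccc(OC)cc5)c(Br)c4c3[C@@H]2c2cc(OC)cc(OC)c2[C@H](c2ccc(OC)cc2OC)C4)cc1 | intermediate (key-step product)
21 | 3,5-dimethoxybenzonitrile | COc1cc(C#N)cc(OC)c1 | starting material
22 | (2R,3S,10S)-aryllithium from 20 (Li in place of Br on Cd) | COc1ccc([C@@H]2Oc3cc(OCc5ccc(OC)cc5)c([Li])c4c3[C@@H]2c2cc(OC)cc(OC)c2[C@H](c2ccc(OC)cc2OC)C4)cc1 | intermediate (not isolated)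
23 | (2R,3S,10S)-lithium ketimide (Cd–C(=NLi)–3,5-dimethoxyphenyl) | COc1ccc([C@@H]2Oc3cc(OCc5ccc(OC)cc5)c(C(=N[Li])c6cc(OC)cc(OC)c6)c4c3[C@@H]2c2cc(OC)cc(OC)c2[C@H](c2ccc(OC)cc2OC)C4)cc1 | intermediate (not isolated)
24 | (2R,3S,10S)-hydrazone (Cd–C(=NNH2)–3,5-dimethoxyphenyl, C=N geometry not assigned) | COc1ccc([C@@H]2Oc3cc(OCc5ccc(OC)cc5)c(C(=NN)c6cc(OC)cc(OC)c6)c4c3[C@@H]2c2cc(OC)cc(OC)c2[C@H](c2ccc(OC)cc2OC)C4)cc1 | intermediate
25 | (2R,3S,10S)-diazo compound (Cd–C(=N2)–3,5-dimethoxyphenyl) | COc1ccc([C@@H]2Oc3cc(OCc5ccc(OC)cc5)c(C(=[N+]=[N-])c6cc(OC)cc(OC)c6)c4c3[C@@H]2c2cc(OC)cc(OC)c2[C@H](c2ccc(OC)cc2OC)C4)cc1 | intermediate (not isolated)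
26 | (2R,3S,10S,2′S,3′R)-octamethyl ether of the target skeleton, both dihydrofurans cis | COc1ccc([C@@H]2Oc3cc4c(c5c3[C@@H]2c2cc(OC)cc(OC)c2[C@H](c2ccc(OC)cc2OC)C5)[C@@H](c2cc(OC)cc(OC)c2)[C@@H](c2ccc(OC)cc2)O4)cc1 | intermediate
27 | (2S,3S,10S,2′R,3′R)-octamethyl ether of the target, both dihydrofurans trans | COc1ccc([C@H]2Oc3cc4c(c5c3[C@@H]2c2cc(OC)cc(OC)c2[C@H](c2ccc(OC)cc2OC)C5)[C@@H](c2cc(OC)cc(OC)c2)[C@H](c2ccc(OC)cc2)O4)cc1 | intermediate
28 | CNP0154047.3, (2S,3S,10S,2′R,3′R)-octaphenol | Oc1ccc([C@H]2Oc3cc4c(c5c3[C@@H]2c2cc(O)cc(O)c2[C@H](c2ccc(O)cc2O)C5)[C@@H](c2cc(O)cc(O)c2)[C@H](c2ccc(O)cc2)O4)cc1 | target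

Total step count: 17
Longest linear sequence: 14 steps (steps 1, 3, 4 and 7 to 17)

Steps most likely to fail

1. Step 13 (key step). The carbene may be lost to azine or dimer formation, or hydrogen may be delivered to the wrong face at C3 if neither catalyst antipode is matched with the C10 centre. Fallback, setting out from 17 and returning at 27: 4-methoxybenzylmagnesium chloride adds to the ketone to give the tertiary carbinol F1. TFA with anisole as cation trap dehydrates it and removes both 4-methoxybenzyl ethers to give the ortho-hydroxystilbene F2, not isolated, which cyclises through the 4-methoxybenzylic cation to the trans dihydrofuran bromophenol F3, C3 then resting on substrate control. Treatment of F3 with t-BuLi (3.1 equiv) and 3,5-dimethoxybenzaldehyde gives the ortho-hydroxybenzhydrol F4. Base-mediated [4+1] annulation of F4 (ortho-quinone methide pathway) with the ylide of (4-methoxybenzyl)dimethylsulfonium triflate and Cs2CO3 closes the outer trans dihydrofuran and gives 27.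

2. Step 15. The hindered carbene may insert into the tertiary C10–H bond, which is also 1,5 to it, instead of the ether CH2, or the facial control at C3′ may be poor. Fallback, setting out from 20 and returning at 27: TFA with anisole removes the remaining 4-methoxybenzyl ether and epimerises C2, which gives the bromophenol F3 of the first fallback. The same two operations (aryllithium addition to 3,5-dimethoxybenzaldehyde to give the ortho-hydroxybenzhydrol F4, then sulfur ylide [4+1] annulation) lead to 27. This fallback makes no compound beyond F3 and F4.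

3. Step 4. The two aryl groups may be discriminated poorly (low enantiomeric purity at the future C10), or hydrocupration of the crowded alkene may be slow. Fallback, setting out from 6 and returning at 12: hydroboration with 9-BBN-H gives the racemic alkylborane F5, not isolated, which is coupled with 10 (Pd(dppf)Cl2, aqueous K3PO4, THF) to the racemic ester F6. TFA gives the racemic acid F7. Crystallisation with 1-phenylethylamine (whichever enantiomer gives the less soluble salt of the S acid) gives the salt F8. Acidification releases 12, which is cyclised with TFAA as in step 8.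

Further compounds
F1 | step 13 | (10S)-1-bromo-10-(2,4-dimethoxyphenyl)-7,9-dimethoxy-5-(4-methoxybenzyl)-2,4-bis[(4-methoxybenzyl)oxy]-10,11-dihydro-5H-dibenzo[a,d][7]annulen-5-ol (C5 epimers) | OC1(Cc2ccc(OC)cc2)c2cc(OC)cc(OC)c2[C@H](c2ccc(OC)cc2OC)Cc2c(Br)c(OCc3ccc(OC)cc3)cc(OCc3ccc(OC)cc3)c21
F2 | step 13 | (10S)-1-bromo-10-(2,4-dimethoxyphenyl)-7,9-dimethoxy-5-(4-methoxybenzylidene)-10,11-dihydro-5H-dibenzo[a,d][7]annulene-2,4-diol (alkene geometry not assigned) | COc1ccc(C=C2c3cc(OC)cc(OC)c3[C@H](c3ccc(OC)cc3OC)Cc3c(Br)c(O)cc(O)c32)cc1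
F3 | step 13 | (2S,3S,10S)-bromophenol, trans inner dihydrofuran (Cc OH, Cd Br) | COc1ccc([C@H]2Oc3cc(O)c(Br)c4c3[C@@H]2c2cc(OC)cc(OC)c2[C@H](c2ccc(OC)cc2OC)C4)cc1
F4 | step 13 | (2S,3S,10S)-ortho-hydroxybenzhydrol (Cc OH, Cd CH(OH)-3,5-dimethoxyphenyl, carbinol epimers) | COc1ccc([C@H]2Oc3cc(O)c(C(O)c5cc(OC)cc(OC)c5)c4c3[C@@H]2c2cc(OC)cc(OC)c2[C@H](c2ccc(OC)cc2OC)C4)cc1
F0 | step 15 | none | none
F5 | step 4 | racemic tert-butyl 2-[2-(9-borabicyclo[3.3.1]nonan-9-yl)-1-(2,4-dimethoxyphenyl)ethyl]-3,5-dimethoxybenzoate | CC(C)(C)OC(=O)c1cc(OC)cc(OC)c1C(c1ccc(OC)cc1OC)CB1C2CCCC1CCC2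
F6 | step 4 | racemic tert-butyl 2-[2-[3,5-bis(benzyloxy)-2-bromophenyl]-1-(2,4-dimethoxyphenyl)ethyl]-3,5-dimethoxybenzoate | CC(C)(C)OC(=O)c1cc(OC)cc(OC)c1C(c1ccc(OC)cc1OC)Cc1cc(OCc2ccccc2)cc(OCc2ccccc2)c1Br
F7 | step 4 | racemic 2-[2-[3,5-bis(benzyloxy)-2-bromophenyl]-1-(2,4-dimethoxyphenyl)ethyl]-3,5-dimethoxybenzoic acid | OC(=O)c1cc(OC)cc(OC)c1C(c1ccc(OC)cc1OC)Cc1cc(OCc2ccccc2)cc(OCc2ccccc2)c1Br
F8 | step 4 | 1-phenylethylammonium salt of the S acid 12 (one amine enantiomer, its stereochemistry not shown) | [O-]C(=O)c1cc(OC)cc(OC)c1[C@H](c1ccc(OC)cc1OC)Cc1cc(OCc2ccccc2)cc(OCc2ccccc2)c1Br.CC([NH3+])c1ccccc1
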